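## The problem

Target 16 is an achiral isoflavone. Ring A carries one hydroxyl (C7), ring C is the 4-pyranone, and ring B is attached to C3 through C1'. C1' lies between two hydroxyls (C2', C6'), and ring B also carries a methoxy group at C4' and a prenyl group at C3'. Five of the six ring B positions are therefore substituted, and its three oxygens must be told apart.

The C3–C1' axis is the congested point. A reaction that makes this bond, or that needs a reagent to reach C3 past the two ortho oxygens, is at a disadvantage, and 2,6-dioxygenated arylboron reagents lose boron easily.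

There is no stereocentre in 16. The only one that arises on the way (C3 of an isoflavanone) is erased again, so no element of stereocontrol is needed.

The fragile parts are the prenyl group and the electron-rich phenols. Strong acid protonates the prenyl alkene, which the neighbouring 2'-hydroxyl then traps as a chroman; hydrogenolysis would saturate it; its CH2 is both benzylic and allylic. The phenols need protecting groups that come off without hydrogen and without strong acid.

The feature that opens the route is that the C4 carbonyl is a single carbon flanked by C4a of ring A and by C3. It can be brought in as carbon monoxide. Once an aryl vinyl ketone has been assembled in this way, the ring A oxygen ortho to the carbonyl only has to add to the terminal carbon (C2) to close ring C.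

## Retrosynthesis

**16 from 15.** The three O–CH2 acetal bonds at O7, O2' and O6' are cut, leading back to the tris-MOM ether 15. Benzyl ethers would need hydrogenolysis, which the prenyl alkene does not survive. Aryl silyl ethers would not last in hot carbonate during the key step. Methyl ethers could not be distinguished from the 4'-methoxy group. Compound 15 has no free phenol and so tolerates base, palladium and oxidants. The forward step must be an acetal cleavage mild enough to leave the prenyl/2'-hydroxyl pair uncyclised.

**15 from 13.** The C2=C3 double bond is taken back to the C2H2–C3H unit of the racemic isoflavanone 13. This adjustment of oxidation level is the price of building ring C from carbon monoxide and a plain 1,1-disubstituted alkene. The neighbouring choice, a vinyl partner that already carries a leaving group at the future C2, would be far harder to prepare. The forward reaction must dehydrogenate without forming a bond at C3, which is shielded on both faces by the ortho MOM ethers, and must spare the prenyl group. Silyl enol ether 14 and its oxidation with 2-iodoxybenzoic acid (IBX) and 4-methoxypyridine N-oxide answer this, because hydrogen is removed from C2 by electron transfer.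

**13 from 10, 11 and 7.** Three bonds are cut at once. O1–C2 is opened by retro-oxa-Michael reaction to the hydroxyaryl vinyl ketone 12. C4–C4a and C3–C4 are then cut on either side of the carbonyl, giving iodophenol 10, carbon monoxide 11 and alkenylboronate 7.
- Against the C3–C1' cut: cross-coupling of a 3-halochromone with a ring B boron reagent would need a di-ortho-oxygenated arylboron compound that is both hindered and prone to protodeboronation.
- Against the deoxybenzoin route: it would need a Lewis-acid acylation of resorcinol in the presence of a prenyl group and acetals.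
- For the chosen cut: the crowded C1' is left alone, and 13 falls into two aromatic pieces of similar size plus a gas.
- Asked of the forward reaction: CO insertion must precede transmetalation, and the phenoxide must wait for the enone instead of capturing the aroyl–palladium intermediate.

**7 from 5 and 6, and 5 from 4.** The C–B bond of 7 is cut to enol triflate 5 and B2pin2 6. The C–O bond of 5 leads to methyl ketone 4. Hydroboration of the corresponding aryl alkyne was the neighbouring option, but its regiochemistry is uncertain for an electron-rich, di-ortho-substituted aryl group. In 5 the position of boron is fixed by the position of the ketone oxygen. The forward steps are kinetic O-triflation of the only possible enolate and a Miyaura borylation.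

**4 from 3, and 3 from 1 and 2.** The two MOM acetal bonds of 4 are cut to diphenol 3. The C3'–CH2 bond of 3 is cut to the purchased acetophenone 1 and prenyl bromide 2. Compound 1 is symmetric, so its two open ring positions are equivalent and the regiochemical question of ring B disappears: any C-monoprenylation gives 3. Only C- against O-alkylation has to be managed.

**10 from 9, and 9 from 8.** The C–I bond of 10 is cut to 3-(methoxymethoxy)phenol 9, and its acetal bond to resorcinol 8. Iodinating 9 ortho to the free hydroxyl is preferred to mono-protecting 4-iodoresorcinol. There the two hydroxyls differ little, and the more acidic one is the wrong one.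

## Roads not taken

**Alternative 1:** The cut is at C3–C4 and O1–C2. In the forward sense 2,4-diacetoxybenzoyl chloride A1 acylates the β-carbon of the ring B morpholine enamine A2. Methanolic K2CO3 and then acetic acid free the ring A phenol, which displaces morpholine at C2 to give the 2',6'-bis-MOM isoflavone A3.
- Merits: A3 is already at the isoflavone oxidation level. No palladium and no toxic gas are needed. Only two acetals remain to be removed.
- Weak points: A2 presupposes a two-carbon side chain at the aldehyde oxidation level on ring B. From the available ketone 1 this would need an oxidative aryl shift or a one-carbon homologation, both awkward beside a prenyl group and acetals. The acylated carbon is the one that bears the di-ortho-substituted aryl group, and it must be reached by bimolecular attack on an acid chloride. A1 can also transfer its own acetyl groups.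
- Comparison: this road is better than the chosen plan in oxidation-state economy, since it needs no counterpart to step 8. The chosen plan sets against this that its ring B partner 7 comes in two steps from ketone 4, and that the bond at the crowded carbon forms by reductive elimination from palladium and not by intermolecular attack of a hindered nucleophile.

**Alternative 2:** Ring B is built last by a Danheiser benzannulation. The 3-siloxycyclobutenone A4, which already carries the chromone at its C4, is heated with the methoxyalkyne A5. The vinylketene adds the alkyne and the dienylketene electrocyclises, forming C2'–C3' and C4'–C5' and giving the 7,6'-bis-TIPS ether A6.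
- Merits: the substitution pattern of ring B is dictated by the reaction, the prenyl group arrives on the alkyne, and no hindered bond to C1' has to be made. The endgame is a fluoride desilylation.
- Weak points: A4 and A5 are each multi-step, sensitive compounds. A4 has an enolisable C4–H next to a chromone. The thermolysis exposes an alkynyl ether and a chromone, itself an acceptor for ketenes, to prolonged heating.
- Comparison: in regiocontrol of ring B and in the mildness of the final deprotection this road is better than the chosen plan, which has to accept a modest C-prenylation (step 1) and an acidic last step. The chosen plan sets against this a much shorter sequence from purchasable aromatic compounds and the absence of strained or thermally labile intermediates.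

**Alternative 3:** Only C4–C4a is cut. The (Z)-aryloxyacrylate A7 undergoes bromine–lithium exchange with t-BuLi at very low temperature, and the aryllithium closes onto the methyl ester (Parham cyclisation) to give the tris-MOM isoflavone A8, which is the same compound as 15.
- Merits: it reaches 15 directly and so saves the dehydrogenation. It uses no CO.
- Weak points: A7 again requires ring B to carry a CH2–CO2Me side chain before the enol ether is made, which is the same homologation problem as in Alternative 1. The β-aryloxyacrylate is itself an acceptor for t-BuLi and can lose aryloxide by addition–elimination. Closure demands the Z geometry. The key step forms one bond where the chosen step forms three.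
- Comparison: in step count after the key step this road is better by one step. The chosen plan sets against this catalytic, non-cryogenic conditions, late convergence of two fragments, and a ring B partner that needs no homologation.

Key step: step 7

Remarks on the chemistry:
- Compounds 1, 2, 6, 8 and 11 are taken as purchased materials.
- Compound 13 is made and used as the racemate, since its only stereocentre (C3) becomes sp2 in step 8 and the target is achiral.

## Route

Step 1
Reactants: 1 1-(2,6-dihydroxy-4-methoxyphenyl)ethan-1-one; 2 1-bromo-3-methylbut-2-ene (prenyl bromide)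
Product: 3 1-[2,6-dihydroxy-4-methoxy-3-(3-methylbut-2-en-1-yl)phenyl]ethan-1-one
Conditions: 2 (1.1 equiv), 10% aq KOH, 0 °C → rt
Reagents that add atoms: none
Why: C-alkylation of an ambident phloroglucinol-type phenoxide in water, where solvation of oxygen steers the allylic bromide to carbon (classical C-prenylation of acylphloroglucinols); the two open ring positions of 1 are equivalent, so only one C-monoprenyl isomer can form, and the O-prenyl and diprenyl by-products are expected to be separable.

Step 2
Reactants: 3 1-[2,6-dihydroxy-4-methoxy-3-(3-methylbut-2-en-1-yl)phenyl]ethan-1-one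
Product: 4 1-[4-methoxy-2,6-bis(methoxymethoxy)-3-(3-methylbut-2-en-1-yl)phenyl]ethan-1-one
Conditions: NaH (2.6 equiv), MOMCl (2.6 equiv), DMF, 0 °C → rt
Reagents that add atoms: chloromethyl methyl ether, COCCl
Why: O-alkylation of both sodium phenoxides with MOMCl; NaH is used because the second hydroxyl is hydrogen-bonded to the acetyl group and does not react under amine-base conditions.

Step 3
Reactants: 4 1-[4-methoxy-2,6-bis(methoxymethoxy)-3-(3-methylbut-2-en-1-yl)phenyl]ethan-1-one
Product: 5 1-[4-methoxy-2,6-bis(methoxymethoxy)-3-(3-methylbut-2-en-1-yl)phenyl]ethenyl trifluoromethanesulfonate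
Conditions: KN(SiMe3)2 (1.2 equiv), THF, −78 °C; PhNTf2 (1.2 equiv), −78 → 0 °C; rapid filtration through Et3N-deactivated silica
Reagents that add atoms: N-phenylbis(trifluoromethanesulfonimide), O=S(=O)(N(c1ccccc1)S(=O)(=O)C(F)(F)F)C(F)(F)F
Why: Kinetic deprotonation of the methyl ketone, its only enolisable position, and O-sulfonylation of the potassium enolate (enol triflate formation); the product is kept cold and handled on basified silica because an electron-rich 1-arylvinyl triflate can ionise.

Step 4
Reactants: 5 1-[4-methoxy-2,6-bis(methoxymethoxy)-3-(3-methylbut-2-en-1-yl)phenyl]ethenyl trifluoromethanesulfonate; 6 bis(pinacolato)diboron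
Product: 7 2-{1-[4-methoxy-2,6-bis(methoxymethoxy)-3-(3-methylbut-2-en-1-yl)phenyl]ethenyl}-4,4,5,5-tetramethyl-1,3,2-dioxaborolane
Conditions: 6 (1.1 equiv), PdCl2(PPh3)2 (3 mol %), PPh3 (6 mol %), KOPh (1.5 equiv), toluene, 50 °C
Reagents that add atoms: none
Why: Miyaura borylation of an alkenyl triflate: oxidative addition of the C–OTf bond to zerovalent palladium, phenoxide-assisted transmetalation with B2pin2 and reductive elimination put boron exactly where the ketone oxygen stood, so no regiochemical question arises.

Step 5
Reactants: 8 resorcinol
Product: 9 3-(methoxymethoxy)phenol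
Conditions: 8 (3 equiv), NaH (1.0 equiv), MOMCl (1.0 equiv), DMF, 0 °C → rt
Reagents that add atoms: chloromethyl methyl ether, COCCl
Why: Statistical mono-protection of a symmetric diphenol; the excess of cheap resorcinol suppresses the bis-ether and unreacted 8 is removed by aqueous washing.

Step 6
Reactants: 9 3-(methoxymethoxy)phenol
Product: 10 2-iodo-5-(methoxymethoxy)phenol
Conditions: I2 (1.0 equiv), NaHCO3 (1.2 equiv), THF–H2O (1:1), 0 °C
Reagents that add atoms: iodine, II
Why: Electrophilic iodination of the phenoxide under aqueous bicarbonate goes ortho to the free hydroxyl, and of the two ortho sites the one para to the MOM ether is the less hindered, as in the iodination of other 3-alkoxyphenols; the minor isomer iodinated between the two oxygens should be separable, and the acetal is stable to the mildly basic medium.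

Step 7
Reactants: 10 2-iodo-5-(methoxymethoxy)phenol; 11 carbon monoxide; 7 2-{1-[4-methoxy-2,6-bis(methoxymethoxy)-3-(3-methylbut-2-en-1-yl)phenyl]ethenyl}-4,4,5,5-tetramethyl-1,3,2-dioxaborolane
Product: 13 rac-3-[4-methoxy-2,6-bis(methoxymethoxy)-3-(3-methylbut-2-en-1-yl)phenyl]-7-(methoxymethoxy)-2,3-dihydro-4H-chromen-4-one, via ring-opened 2-hydroxyaryl 1-arylvinyl ketone 12 (not isolated)
Conditions: 11 (1 atm), 7 (1.3 equiv), Pd(OAc)2 (5 mol %), n-BuP(1-adamantyl)2 (10 mol %), K2CO3 (3 equiv), anisole–H2O (20:1), 80 °C, 10 added over 4 h
Reagents that add atoms: none
Why: Pd(OAc)2 is reduced in situ to zerovalent palladium, which inserts into the C–I bond of 10; migratory insertion of CO gives the aroyl complex of divalent palladium, held as a five-membered chelate by the ortho phenoxide. Base-assisted transmetalation with the alkenylboronate 7 and reductive elimination release the 2-hydroxyaryl 1-arylvinyl ketone 12, so that C4–C4a and C3–C4 are formed. The closest known reaction type is the carbonylative Suzuki–Miyaura coupling of aryl iodides with alkenylboron reagents to aryl vinyl ketones, and the ring closure is the known spontaneous cyclisation of 2-hydroxyaryl 1-arylvinyl ketones to isoflavanones. Ring C closes by 6-endo-trig oxa-Michael addition of the ring A phenoxide to the unsubstituted CH2 terminus of the enone (O1–C2), followed by protonation of the enolate at C3. The C3 stereocentre is created in that protonation without any controlling element, so 13 is racemic, which is of no consequence because C3 becomes sp2 in step 8. The step needs carbonylative and not direct coupling: CO insertion into the electron-rich aryl–palladium bond is fast, whereas transmetalation of the di-ortho-substituted 1-arylvinylboronate is slow, so the aryl–palladium species is carbonylated before it meets boron. It also needs C-acylation and not ester formation by the phenoxide, which is served by adding 10 slowly to an excess of 7 and by chelation of the phenoxide to palladium. Only the ring A oxygen can add to the enone because the ring B oxygens are MOM ethers.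

Step 8
Reactants: 13 rac-3-[4-methoxy-2,6-bis(methoxymethoxy)-3-(3-methylbut-2-en-1-yl)phenyl]-7-(methoxymethoxy)-2,3-dihydro-4H-chromen-4-one
Product: 15 3-[4-methoxy-2,6-bis(methoxymethoxy)-3-(3-methylbut-2-en-1-yl)phenyl]-7-(methoxymethoxy)-4H-chromen-4-one, via trimethylsilyl enol ether 14 (not isolated)
Conditions: TMSCl (2 equiv, present before the base), LiN(i-Pr)2 (1.3 equiv), THF, −78 °C; concentrate; IBX (1.5 equiv), 4-methoxypyridine N-oxide (1.5 equiv), DMSO, rt
Reagents that add atoms: chlorotrimethylsilane, C[Si](C)(C)Cl (its silyl group is present in 14 only and is absent from 15)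
Why: Internal-quench silylation traps the C3 enolate on oxygen before it can expel the ring phenoxide, and the oxidation of silyl enol ethers to enones by IBX with 4-methoxypyridine N-oxide removes hydrogen from C2 by electron transfer, so no bond has to form at C3, which is shielded on both faces by the ortho MOM ethers; the prenyl group and the acetals are inert at room temperature.

Step 9
Reactants: 15 3-[4-methoxy-2,6-bis(methoxymethoxy)-3-(3-methylbut-2-en-1-yl)phenyl]-7-(methoxymethoxy)-4H-chromen-4-one
Product: 16 3-[2,6-dihydroxy-4-methoxy-3-(3-methylbut-2-en-1-yl)phenyl]-7-hydroxy-4H-chromen-4-one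
Conditions: HCl (2 M), MeOH–H2O, 40 °C
Reagents that add atoms: none
Why: Acid-catalysed acetal exchange with methanol removes all three MOM groups; dilute acid at moderate temperature is chosen so that the prenyl alkene is not protonated and trapped by the 2'-hydroxyl as a chroman.

## Compound list

1 | 1-(2,6-dihydroxy-4-methoxyphenyl)ethan-1-one | CC(=O)c1c(O)cc(OC)cc1O | starting material
2 | 1-bromo-3-methylbut-2-ene (prenyl bromide) | CC(C)=CCBr | starting material
3 | 1-[2,6-dihydroxy-4-methoxy-3-(3-methylbut-2-en-1-yl)phenyl]ethan-1-one | CC(=O)c1c(O)cc(OC)c(CC=C(C)C)c1O | intermediate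
4 | 1-[4-methoxy-2,6-bis(methoxymethoxy)-3-(3-methylbut-2-en-1-yl)phenyl]ethan-1-one | CC(=O)c1c(OCOC)cc(OC)c(CC=C(C)C)c1OCOC | intermediate
5 | 1-[4-methoxy-2,6-bis(methoxymethoxy)-3-(3-methylbut-2-en-1-yl)phenyl]ethenyl trifluoromethanesulfonate | C=C(OS(=O)(=O)C(F)(F)F)c1c(OCOC)cc(OC)c(CC=C(C)C)c1OCOC | intermediate
6 | bis(pinacolato)diboron | CC1(C)OB(OC1(C)C)B1OC(C)(C)C(C)(C)O1 | starting material
7 | 2-{1-[4-methoxy-2,6-bis(methoxymethoxy)-3-(3-methylbut-2-en-1-yl)phenyl]ethenyl}-4,4,5,5-tetramethyl-1,3,2-dioxaborolane | C=C(B1OC(C)(C)C(C)(C)O1)c1c(OCOC)cc(OC)c(CC=C(C)C)c1OCOC | intermediate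
8 | resorcinol | Oc1cccc(O)c1 | starting material
9 | 3-(methoxymethoxy)phenol | COCOc1cccc(O)c1 | intermediate
10 | 2-iodo-5-(methoxymethoxy)phenol | COCOc1ccc(I)c(O)c1 | intermediate
11 | carbon monoxide | [C-]#[O+] | starting material
12 | 1-[2-hydroxy-4-(methoxymethoxy)phenyl]-2-[4-methoxy-2,6-bis(methoxymethoxy)-3-(3-methylbut-2-en-1-yl)phenyl]prop-2-en-1-one | C=C(C(=O)c1ccc(OCOC)cc1O)c1c(OCOC)cc(OC)c(CC=C(C)C)c1OCOC | intermediate
13 | rac-3-[4-methoxy-2,6-bis(methoxymethoxy)-3-(3-methylbut-2-en-1-yl)phenyl]-7-(methoxymethoxy)-2,3-dihydro-4H-chromen-4-one (racemic at C3) | COCOc1ccc2c(c1)OCC(c1c(OCOC)cc(OC)c(CC=C(C)C)c1OCOC)C2=O | intermediate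
14 | 3-[4-methoxy-2,6-bis(methoxymethoxy)-3-(3-methylbut-2-en-1-yl)phenyl]-7-(methoxymethoxy)-4-(trimethylsilyloxy)-2H-chromene | COCOc1ccc2c(c1)OCC(c1c(OCOC)cc(OC)c(CC=C(C)C)c1OCOC)=C2O[Si](C)(C)C | intermediate
15 | 3-[4-methoxy-2,6-bis(methoxymethoxy)-3-(3-methylbut-2-en-1-yl)phenyl]-7-(methoxymethoxy)-4H-chromen-4-one | COCOc1ccc2c(c1)occ(-c1c(OCOC)cc(OC)c(CC=C(C)C)c1OCOC)c2=O | intermediate
16 | 3-[2,6-dihydroxy-4-methoxy-3-(3-methylbut-2-en-1-yl)phenyl]-7-hydroxy-4H-chromen-4-one | COc1cc(O)c(-c2coc3cc(O)ccc3c2=O)c(O)c1CC=C(C)C | target

## Step count and risks

Total step count: 9. Longest linear sequence: 7 steps (steps 1, 2, 3, 4, 7, 8, 9); the ring A branch (steps 5 and 6) joins at step 7.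

Least certain steps:

**Step 7 (key step).** Two processes are most likely to go wrong. The aroyl–palladium intermediate may be captured by phenoxide, giving aryl esters and oligomers. Transmetalation of the hindered 1-arylvinylboronate may be so slow that protodeboronation or hydroxycarbonylation takes over. Direct coupling without CO is a lesser concern.

The fallback reverses the roles of the partners. It sets out from 10. Miyaura borylation with 6 (PdCl2(dppf), KOAc, dioxane, 80 °C) gives 5-(methoxymethoxy)-2-(4,4,5,5-tetramethyl-1,3,2-dioxaborolan-2-yl)phenol F1. The known carbonylative Suzuki coupling of an enol triflate with an arylboron reagent is then applied to triflate 5, 11 and F1 (PdCl2(dppf), K2CO3, dioxane, 70 °C). Here the boron partner is unhindered and transfers quickly to the acryloyl–palladium intermediate. The same enone 12 results and closes to 13, where the route is rejoined.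

**Step 3.** Ionisation of the enol triflate to an aryl-stabilised vinyl cation would return ketone 4 on work-up or on silica. Base-induced loss of triflic acid to the alkyne is also possible.

The fallback sets out from 4. LiN(i-Pr)2 and ClP(O)(OEt)2 give diethyl 1-[4-methoxy-2,6-bis(methoxymethoxy)-3-(3-methylbut-2-en-1-yl)phenyl]ethenyl phosphate F2. Excess LiN(i-Pr)2 eliminates phosphate to give 2-ethynyl-5-methoxy-1,3-bis(methoxymethoxy)-4-(3-methylbut-2-en-1-yl)benzene F3. Hydroalumination with i-Bu2AlH and catalytic Ni(dppp)Cl2, which places aluminium at the internal carbon of aryl alkynes, gives diisobutyl{1-[4-methoxy-2,6-bis(methoxymethoxy)-3-(3-methylbut-2-en-1-yl)phenyl]ethenyl}aluminium F4, which is not isolated. Treatment with 2-methoxy-4,4,5,5-tetramethyl-1,3,2-dioxaborolane converts it into 7, where the route is rejoined without passing through 5.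

**Step 8.** The enolate may open ring C by β-elimination of the ring phenoxide before it is silylated. The ring-opened silyl ether returns to 13 on desilylation and can be recycled. The oxidation of the tetrasubstituted, hindered enol ether may also stall, or may spread to the benzylic-allylic CH2 of the prenyl group.

The fallback sets out from 14. NBS (THF, −78 °C) gives rac-3-bromo-3-[4-methoxy-2,6-bis(methoxymethoxy)-3-(3-methylbut-2-en-1-yl)phenyl]-7-(methoxymethoxy)-2,3-dihydro-4H-chromen-4-one F5. Dehydrobromination with DBU (THF, rt), the classical passage from 3-bromochromanones to chromones, gives 15, where the route is rejoined.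

**Step 1.** Competing O-alkylation and double alkylation, together with hydrolysis of the bromide, can keep the conversion to 3 low.

The fallback sets out from 1. Mono-O-alkylation with 2 (K2CO3, acetone, reflux; the second hydroxyl stays hydrogen-bonded) gives 1-{2-hydroxy-4-methoxy-6-[(3-methylbut-2-en-1-yl)oxy]phenyl}ethan-1-one F6. A para-Claisen–Cope rearrangement in hot N,N-diethylaniline (about 200 °C) moves the prenyl group, in its linear form, to the ring position para to the ether oxygen. Because of the symmetry of 1, the product is 3, where the route is rejoined.

## Further compounds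

F1 | step 7 | 5-(methoxymethoxy)-2-(4,4,5,5-tetramethyl-1,3,2-dioxaborolan-2-yl)phenol | COCOc1ccc(B2OC(C)(C)C(C)(C)O2)c(O)c1
F2 | step 3 | diethyl 1-[4-methoxy-2,6-bis(methoxymethoxy)-3-(3-methylbut-2-en-1-yl)phenyl]ethenyl phosphate | C=C(OP(=O)(OCC)OCC)c1c(OCOC)cc(OC)c(CC=C(C)C)c1OCOC
F3 | step 3 | 2-ethynyl-5-methoxy-1,3-bis(methoxymethoxy)-4-(3-methylbut-2-en-1-yl)benzene | C#Cc1c(OCOC)cc(OC)c(CC=C(C)C)c1OCOC
F4 | step 3 | diisobutyl{1-[4-methoxy-2,6-bis(methoxymethoxy)-3-(3-methylbut-2-en-1-yl)phenyl]ethenyl}aluminium | C=C([Al](CC(C)C)CC(C)C)c1c(OCOC)cc(OC)c(CC=C(C)C)c1OCOC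
F5 | step 8 | rac-3-bromo-3-[4-methoxy-2,6-bis(methoxymethoxy)-3-(3-methylbut-2-en-1-yl)phenyl]-7-(methoxymethoxy)-2,3-dihydro-4H-chromen-4-one | COCOc1ccc2c(c1)OCC(Br)(c1c(OCOC)cc(OC)c(CC=C(C)C)c1OCOC)C2=O
F6 | step 1 | 1-{2-hydroxy-4-methoxy-6-[(3-methylbut-2-en-1-yl)oxy]phenyl}ethan-1-one | CC(=O)c1c(O)cc(OC)cc1OCC=C(C)C
A1 | alternative 1 | 2,4-diacetoxybenzoyl chloride | CC(=O)Oc1ccc(C(=O)Cl)c(OC(C)=O)c1
A2 | alternative 1 | 4-{(E)-2-[4-methoxy-2,6-bis(methoxymethoxy)-3-(3-methylbut-2-en-1-yl)phenyl]ethenyl}morpholine | O1CCN(CC1)/C=C/c1c(OCOC)cc(OC)c(CC=C(C)C)c1OCOC
A3 | alternative 1 | 7-hydroxy-3-[4-methoxy-2,6-bis(methoxymethoxy)-3-(3-methylbut-2-en-1-yl)phenyl]-4H-chromen-4-one | Oc1ccc2c(c1)occ(-c1c(OCOC)cc(OC)c(CC=C(C)C)c1OCOC)c2=O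
A4 | alternative 2 | rac-4-{4-oxo-7-[tri(propan-2-yl)silyloxy]-4H-chromen-3-yl}-3-[tri(propan-2-yl)silyloxy]cyclobut-2-en-1-one | O=C1C=C(O[Si](C(C)C)(C(C)C)C(C)C)C1c1coc2cc(O[Si](C(C)C)(C(C)C)C(C)C)ccc2c1=O
A5 | alternative 2 | 1-methoxy-5-methylhex-4-en-1-yne | COC#CCC=C(C)C
A6 | alternative 2 | 3-{2-hydroxy-4-methoxy-3-(3-methylbut-2-en-1-yl)-6-[tri(propan-2-yl)silyloxy]phenyl}-7-[tri(propan-2-yl)silyloxy]-4H-chromen-4-one | CC(C)[Si](C(C)C)(C(C)C)Oc1ccc2c(c1)occ(-c1c(O)c(CC=C(C)C)c(OC)cc1O[Si](C(C)C)(C(C)C)C(C)C)c2=O
A7 | alternative 3 | methyl (Z)-3-[2-bromo-5-(methoxymethoxy)phenoxy]-2-[4-methoxy-2,6-bis(methoxymethoxy)-3-(3-methylbut-2-en-1-yl)phenyl]prop-2-enoate | COC(=O)/C(=C\Oc1cc(OCOC)ccc1Br)c1c(OCOC)cc(OC)c(CC=C(C)C)c1OCOC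
A8 | alternative 3 | 3-[4-methoxy-2,6-bis(methoxymethoxy)-3-(3-methylbut-2-en-1-yl)phenyl]-7-(methoxymethoxy)-4H-chromen-4-one (identical with 15) | COCOc1ccc2c(c1)occ(-c1c(OCOC)cc(OC)c(CC=C(C)C)c1OCOC)c2=O
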